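**Plan**
- Cuts: (a) the ketone C(=O)–C1' bond to ring A together with the C2'–O bond of the neighbouring phenol, which leads back to 3,5-dimethoxybenzyne and a 2,2-dimethyl-2H-chromene-5-carboxylic acid; (b) the pyran bonds C4–C4a and O1–C2, which lead back to an aryl 1,1-dimethylpropargyl ether of methyl 3,5-dihydroxybenzoate; the chromene C7–OH travels as a MOM ether.
- Enabling feature: on ring A the free OH sits on the carbon next to the ketone-bearing carbon, with OMe on the other neighbour. An o-hydroxyaryl ketone is what an aryne gives on insertion into the CO–OH bond of a carboxylic acid, and the OMe flanking the acylated carbon directs that insertion.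
- Forward order: both benzene rings are bought; ring A is turned into an o-silylaryl triflate; the pyran ring is closed on ring B by propargyl Claisen rearrangement, 1,5-H shift and oxa-6π electrocyclisation; the halves are joined by the aryne insertion; the MOM ether is removed last.
- Stereochemistry: the target has no stereocentre; its only stereo-element, the cis C3=C4 double bond, is fixed by the pyran ring.

Key step: step 8

Remark: the target SMILES carries no stereodescriptor and is treated as achiral; compounds 1 and 9 and all reagents named are taken as purchasable.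

**Route**

Step 1
Reactants: 1 3,5-dimethoxyphenol
Product: 2 3,5-dimethoxyphenyl N-isopropylcarbamate
Conditions: i-PrNCO, Et3N (cat.), CH2Cl2, rt
Reagents that add atoms: isopropyl isocyanate, CC(C)N=C=O
Why: Base-catalysed addition of the phenol O–H across the isocyanate (carbamoylation) should give the secondary carbamate that serves as the ortho-directing group and is later removable under mild base.

Step 2
Reactants: 2 3,5-dimethoxyphenyl N-isopropylcarbamate
Product: 6 3,5-dimethoxy-2-(trimethylsilyl)phenyl N-isopropylcarbamate, via N-silyl carbamate 3 (not isolated), via aryllithium 4 (not isolated), via N-silyl C-silyl carbamate 5 (not isolated)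
Conditions: TBSOTf, TMEDA, Et2O, 0 °C → rt; n-BuLi, TMEDA, −78 °C; TMSCl, −78 °C → rt; aq. NaHSO4
Reagents that add atoms: chlorotrimethylsilane, C[Si](C)(C)Cl; tert-butyldimethylsilyl triflate, CC(C)(C)[Si](C)(C)OS(=O)(=O)C(F)(F)F (TBS present only in 3–5); n-butyllithium, [Li]CCCC (Li present only in 4)
Why: Directed ortho-metalation: in situ N-silylation removes the acidic N–H, the carbamate (strongest director on the ring, reinforced by the adjacent OMe) should guide n-BuLi to the carbon between the carbamate oxygen and OMe (two equivalent positions), TMSCl silylates the aryllithium, and the N–Si bond is hydrolysed on work-up.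

Step 3
Reactants: 6 3,5-dimethoxy-2-(trimethylsilyl)phenyl N-isopropylcarbamate
Product: 8 3,5-dimethoxy-2-(trimethylsilyl)phenyl trifluoromethanesulfonate, via silylphenol 7 (not isolated)
Conditions: DBU, Et2NH, MeCN, 40 °C; then PhNTf2, rt
Reagents that add atoms: N-phenylbis(trifluoromethanesulfonimide), O=S(=O)(N(c1ccccc1)S(=O)(=O)C(F)(F)F)C(F)(F)F
Why: E1cB cleavage of the secondary carbamate (DBU removes N–H, the aryloxide leaves, the isocyanate is trapped by Et2NH as a urea) followed by O-sulfonylation of the phenoxide in the same flask is the established way to o-silylaryl triflate aryne precursors.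

Step 4
Reactants: 9 methyl 3,5-dihydroxybenzoate
Product: 10 methyl 3-hydroxy-5-(methoxymethoxy)benzoate
Conditions: MOMCl (1.0 equiv), i-Pr2NEt, THF, 0 °C → rt
Reagents that add atoms: chloromethyl methyl ether, COCCl
Why: Williamson-type O-alkylation with one equivalent of MOMCl on the symmetric diol should give the mono-ether statistically; unreacted 9 and the bis-ether are separable and 9 can be recycled.

Step 5
Reactants: 10 methyl 3-hydroxy-5-(methoxymethoxy)benzoate
Product: 11 methyl 3-(methoxymethoxy)-5-[(2-methylbut-3-yn-2-yl)oxy]benzoate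
Conditions: 3-chloro-3-methylbut-1-yne, DBU, CuCl2 (cat.), MeCN, 0 °C → rt
Reagents that add atoms: 3-chloro-3-methylbut-1-yne, C#CC(C)(C)Cl
Why: Copper-catalysed propargylic substitution (O-alkylation of the phenol by the tertiary propargylic chloride through a copper acetylide/allenylidene) is the standard entry to aryl 1,1-dimethylpropargyl ethers and tolerates the ester and the MOM ether.

Step 6
Reactants: 11 methyl 3-(methoxymethoxy)-5-[(2-methylbut-3-yn-2-yl)oxy]benzoate
Product: 15 methyl 7-(methoxymethoxy)-2,2-dimethyl-2H-chromene-5-carboxylate, via allenyl dienone 12 (not isolated), via allenylphenol 13 (not isolated), via ortho-quinone methide 14 (not isolated)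
Conditions: PhNEt2, 185 °C
Reagents that add atoms: none
Why: Aromatic propargyl Claisen rearrangement ([3,3]) to the ring carbon between the ether oxygen and the ester, enolisation, 1,5-hydrogen shift and oxa-6π electrocyclisation should give the 2,2-dimethyl-2H-chromene; migration to that carbon is expected because it lies next to the electron-withdrawing ester and para to the OMOM donor, the two known directing effects of meta substituents in aromatic Claisen shifts acting in the same sense.

Step 7
Reactants: 15 methyl 7-(methoxymethoxy)-2,2-dimethyl-2H-chromene-5-carboxylate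
Product: 17 7-(methoxymethoxy)-2,2-dimethyl-2H-chromene-5-carboxylic acid, via lithium carboxylate 16 (not isolated)
Conditions: LiOH·H2O, THF/MeOH/H2O, 50 °C; then 1 M HCl to pH 3–4, 0 °C
Reagents that add atoms: lithium hydroxide, [Li+].[OH-] (its oxygen ends in the carboxyl group of 17; Li present only in 16)
Why: Saponification (BAc2 ester hydrolysis) should proceed with the MOM ether and the chromene untouched by hydroxide, and the brief cold acidification spares the MOM acetal.

Step 8
Reactants: 17 7-(methoxymethoxy)-2,2-dimethyl-2H-chromene-5-carboxylic acid; 8 3,5-dimethoxy-2-(trimethylsilyl)phenyl trifluoromethanesulfonate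
Product: 23 (2-hydroxy-4,6-dimethoxyphenyl)[7-(methoxymethoxy)-2,2-dimethyl-2H-chromen-5-yl]methanone, via cesium carboxylate 18 (not isolated), via 3,5-dimethoxybenzyne 19 (not isolated), via aryl anion 20 (not isolated), via benzoxetene alkoxide 21 (not isolated), via cesium phenoxide 22 (not isolated)
Conditions: CsF, THF, 125 °C (sealed tube)
Reagents that add atoms: cesium fluoride, [Cs+].[F-] (supplies only the Cs+ counter-ion of 18 and 20–22; no atom of it remains in 23)
Why: Fluoride removes the trimethylsilyl group of 8 and triflate leaves to give aryne 19; carboxylate 18 adds through oxygen to the aryne carbon remote from the flanking OMe, the aryl anion 20 so formed (on the carbon between the new ester oxygen and OMe) attacks its own ester carbonyl to give benzoxetene alkoxide 21, and C–O cleavage of that strained ring gives phenoxide 22, protonated to 23, a net insertion of the aryne into the C(acyl)–O bond of the acid. The closest known reaction type is the fluoride-mediated C–O addition of aromatic carboxylic acids to arynes from o-silylaryl triflates, which gives o-hydroxyaryl ketones. The only ring closed is the transient four-membered benzoxetene (4-exo-trig, reopened in the same step); no ring of 23 and no stereocentre is formed, the hemiketal carbon of 21 being destroyed on ring opening. The regioselectivity needed (oxygen on C1, acyl on C2 next to OMe) should be secured by the C3 methoxy group of 19, which distorts the triple bond and inductively stabilises negative charge on C2 so that the nucleophile enters at C1; this places the free OH ortho to the ketone and the OMe groups at the 4- and 6-positions without any protecting group on ring A. The chemoselectivity needed (acyl shift before protonation of 20, no second arylation) rests on the ester sitting directly ortho to the carbanion, on the high temperature, on the MOM ether masking the only other phenol, and on the product phenoxide being chelated to the ketone and flanked on both sides.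

Step 9
Reactants: 23 (2-hydroxy-4,6-dimethoxyphenyl)[7-(methoxymethoxy)-2,2-dimethyl-2H-chromen-5-yl]methanone
Product: 24 (2-hydroxy-4,6-dimethoxyphenyl)(7-hydroxy-2,2-dimethyl-2H-chromen-5-yl)methanone
Conditions: 2 M aq. HCl, MeOH, 40 °C
Reagents that add atoms: none
Why: Acid-catalysed acetal exchange (methanolysis of the MOM ether) should free the C7 phenol, while the aryl methyl ethers, the diaryl ketone and the 2,2-dimethylchromene are expected to survive dilute acid at this temperature.

**Compound list**

1 | 3,5-dimethoxyphenol | COc1cc(O)cc(OC)c1 | starting material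
2 | 3,5-dimethoxyphenyl N-isopropylcarbamate | COc1cc(OC)cc(OC(=O)NC(C)C)c1 | intermediate
3 | 3,5-dimethoxyphenyl N-(tert-butyldimethylsilyl)-N-isopropylcarbamate | COc1cc(OC)cc(OC(=O)N(C(C)C)[Si](C)(C)C(C)(C)C)c1 | intermediate (not isolated)
4 | {2-[(tert-butyldimethylsilyl)(isopropyl)carbamoyloxy]-4,6-dimethoxyphenyl}lithium | [Li]c1c(OC)cc(OC)cc1OC(=O)N(C(C)C)[Si](C)(C)C(C)(C)C | intermediate (not isolated)
5 | 3,5-dimethoxy-2-(trimethylsilyl)phenyl N-(tert-butyldimethylsilyl)-N-isopropylcarbamate | COc1cc(OC)c([Si](C)(C)C)c(OC(=O)N(C(C)C)[Si](C)(C)C(C)(C)C)c1 | intermediate (not isolated)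
6 | 3,5-dimethoxy-2-(trimethylsilyl)phenyl N-isopropylcarbamate | COc1cc(OC)c([Si](C)(C)C)c(OC(=O)NC(C)C)c1 | intermediate
7 | 3,5-dimethoxy-2-(trimethylsilyl)phenol | COc1cc(O)c([Si](C)(C)C)c(OC)c1 | intermediate (not isolated)
8 | 3,5-dimethoxy-2-(trimethylsilyl)phenyl trifluoromethanesulfonate | COc1cc(OC)c([Si](C)(C)C)c(OS(=O)(=O)C(F)(F)F)c1 | intermediate
9 | methyl 3,5-dihydroxybenzoate | COC(=O)c1cc(O)cc(O)c1 | starting material
10 | methyl 3-hydroxy-5-(methoxymethoxy)benzoate | COCOc1cc(O)cc(C(=O)OC)c1 | intermediate
11 | methyl 3-(methoxymethoxy)-5-[(2-methylbut-3-yn-2-yl)oxy]benzoate | COCOc1cc(OC(C)(C)C#C)cc(C(=O)OC)c1 | intermediate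
12 | methyl 3-(methoxymethoxy)-6-(3-methylbuta-1,2-dien-1-yl)-5-oxocyclohexa-1,3-diene-1-carboxylate (racemic, transient) | COCOC1=CC(=O)C(C=C=C(C)C)C(C(=O)OC)=C1 | intermediate (not isolated)
13 | methyl 3-hydroxy-5-(methoxymethoxy)-2-(3-methylbuta-1,2-dien-1-yl)benzoate | COCOc1cc(O)c(C=C=C(C)C)c(C(=O)OC)c1 | intermediate (not isolated)
14 | methyl 3-(methoxymethoxy)-6-(3-methylbut-2-en-1-ylidene)-5-oxocyclohexa-1,3-diene-1-carboxylate | COCOC1=CC(=O)C(=CC=C(C)C)C(C(=O)OC)=C1 | intermediate (not isolated)
15 | methyl 7-(methoxymethoxy)-2,2-dimethyl-2H-chromene-5-carboxylate | COCOc1cc2OC(C)(C)C=Cc2c(C(=O)OC)c1 | intermediate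
16 | lithium 7-(methoxymethoxy)-2,2-dimethyl-2H-chromene-5-carboxylate | COCOc1cc2OC(C)(C)C=Cc2c(C(=O)[O-])c1.[Li+] | intermediate (not isolated)
17 | 7-(methoxymethoxy)-2,2-dimethyl-2H-chromene-5-carboxylic acid | COCOc1cc2OC(C)(C)C=Cc2c(C(=O)O)c1 | intermediate
18 | cesium 7-(methoxymethoxy)-2,2-dimethyl-2H-chromene-5-carboxylate | COCOc1cc2OC(C)(C)C=Cc2c(C(=O)[O-])c1.[Cs+] | intermediate (not isolated)
19 | 3,5-dimethoxybenzyne (1,2-didehydro-3,5-dimethoxybenzene) | COC1=CC(OC)=CC#C1 | intermediate (not isolated)
20 | cesium salt of the C2 carbanion of 3,5-dimethoxyphenyl 7-(methoxymethoxy)-2,2-dimethyl-2H-chromene-5-carboxylate | COc1cc(OC)[c-]c(OC(=O)c2cc(OCOC)cc3OC(C)(C)C=Cc23)c1.[Cs+] | intermediate (not isolated)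
21 | cesium 3,5-dimethoxy-2-[7-(methoxymethoxy)-2,2-dimethyl-2H-chromen-5-yl]-2H-benzo[b]oxet-2-olate | COc1cc(OC)c2c(c1)OC2([O-])c1cc(OCOC)cc3OC(C)(C)C=Cc13.[Cs+] | intermediate (not isolated)
22 | cesium 3,5-dimethoxy-2-[7-(methoxymethoxy)-2,2-dimethyl-2H-chromene-5-carbonyl]phenolate | COc1cc([O-])c(C(=O)c2cc(OCOC)cc3OC(C)(C)C=Cc23)c(OC)c1.[Cs+] | intermediate (not isolated)
23 | (2-hydroxy-4,6-dimethoxyphenyl)[7-(methoxymethoxy)-2,2-dimethyl-2H-chromen-5-yl]methanone | COc1cc(O)c(C(=O)c2cc(OCOC)cc3OC(C)(C)C=Cc23)c(OC)c1 | intermediate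
24 | (2-hydroxy-4,6-dimethoxyphenyl)(7-hydroxy-2,2-dimethyl-2H-chromen-5-yl)methanone | COc1cc(O)c(C(=O)c2cc(O)cc3c2C=CC(C)(C)O3)c(OC)c1 | target

**Totals**

Total step count: 9. Longest linear sequence: 6 steps (9 → 10 → 11 → 15 → 17 → 23 → 24; steps 4–9).

**Steps most likely to fail**

1. Step 8 (aryne insertion). The aryl anion may be protonated before the acyl shift, so that the reaction stops at the aryl ester; the product phenoxide may be arylated by a second aryne; or the aryne may add to the chromene double bond. The fallback replaces the insertion by acyl substitution with an aryllithium and sets out from acid 17 and phenol 1. Acid 17 would be converted (MeNHOMe·HCl, EDC·HCl, DMAP, CH2Cl2) into N-methoxy-N-methyl-7-(methoxymethoxy)-2,2-dimethyl-2H-chromene-5-carboxamide F1. Phenol 1 would be protected (MOMCl, NaH, DMF) as 1,3-dimethoxy-5-(methoxymethoxy)benzene F2. Directed ortho-lithiation of F2 (n-BuLi, TMEDA, THF, 0 °C) is expected between OMOM and OMe, the better-chelating pair, and should give [2,4-dimethoxy-6-(methoxymethoxy)phenyl]lithium F3. Addition of F3 to F1 should give the chelated lithium {[2,4-dimethoxy-6-(methoxymethoxy)phenyl][7-(methoxymethoxy)-2,2-dimethyl-2H-chromen-5-yl](N-methoxy-N-methylamino)}methanolate F4, which collapses on aqueous NH4Cl work-up to [2,4-dimethoxy-6-(methoxymethoxy)phenyl][7-(methoxymethoxy)-2,2-dimethyl-2H-chromen-5-yl]methanone F5. Cleavage of both MOM ethers under the conditions of step 9 returns to the route at target 24.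

2. Step 6 (propargyl Claisen/electrocyclisation). The sigmatropic shift may deliver the side chain to the ring carbon between the two oxygens, that is, positional control may be lost. The fallback fixes the carbon by electrophilic halogenation, sets out from 9 and comes back at 15. Diol 9 would be bis-protected (MOMCl excess, i-Pr2NEt) to methyl 3,5-bis(methoxymethoxy)benzoate F6. Bromination (NBS, MeCN) should give methyl 2-bromo-3,5-bis(methoxymethoxy)benzoate F7, since electrophilic substitution of 3,5-dialkoxybenzoates goes ortho to the ester and the two such positions are equivalent. Stille coupling with tributyl(3-methylbut-2-en-1-yl)stannane (Pd(PPh3)4, CsF, DMF, 100 °C) should give methyl 3,5-bis(methoxymethoxy)-2-(3-methylbut-2-en-1-yl)benzoate F8, and mild acid (HCl, MeOH, rt) methyl 3,5-dihydroxy-2-(3-methylbut-2-en-1-yl)benzoate F9. Dehydrogenative cyclisation with DDQ (benzene, 80 °C) should pass through methyl 3-hydroxy-6-(3-methylbut-2-en-1-ylidene)-5-oxocyclohexa-1,3-diene-1-carboxylate F10 and close by oxa-6π electrocyclisation to methyl 7-hydroxy-2,2-dimethyl-2H-chromene-5-carboxylate F11. MOM protection of F11 (MOMCl, i-Pr2NEt) gives 15.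

3. Step 2 (ortho-metalation/silylation). N-Silylation may be incomplete, in which case N-deprotonation blocks metalation or an anionic 1,3-O→C carbamoyl shift sets in on warming; metalation may also occur between the two methoxy groups. The fallback brings the silyl group in through a halogen, sets out from 1 and comes back at 8. Bromination of 1 (NBS, CH2Cl2, −78 °C) should give 2-bromo-3,5-dimethoxyphenol F12, to be separated from any 4-bromo isomer. O-Silylation (HMDS, THF, 65 °C) should give (2-bromo-3,5-dimethoxyphenoxy)trimethylsilane F13. Bromine–lithium exchange (n-BuLi, THF, −100 °C) should give [2,4-dimethoxy-6-(trimethylsilyloxy)phenyl]lithium F14, which rearranges by 1,3 O→C silyl shift (retro-Brook) to lithium 3,5-dimethoxy-2-(trimethylsilyl)phenoxide F15. Tf2O in the same flask gives 8.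

**Further compounds**

F1 | step 8 | N-methoxy-N-methyl-7-(methoxymethoxy)-2,2-dimethyl-2H-chromene-5-carboxamide | COCOc1cc2OC(C)(C)C=Cc2c(C(=O)N(C)OC)c1
F2 | step 8 | 1,3-dimethoxy-5-(methoxymethoxy)benzene | COCOc1cc(OC)cc(OC)c1
F3 | step 8 | [2,4-dimethoxy-6-(methoxymethoxy)phenyl]lithium | [Li]c1c(OC)cc(OC)cc1OCOC
F4 | step 8 | lithium {[2,4-dimethoxy-6-(methoxymethoxy)phenyl][7-(methoxymethoxy)-2,2-dimethyl-2H-chromen-5-yl](N-methoxy-N-methylamino)}methanolate | [Li+].[O-]C(N(C)OC)(c1c(OC)cc(OC)cc1OCOC)c1cc(OCOC)cc2OC(C)(C)C=Cc12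
F5 | step 8 | [2,4-dimethoxy-6-(methoxymethoxy)phenyl][7-(methoxymethoxy)-2,2-dimethyl-2H-chromen-5-yl]methanone | COCOc1cc(OC)cc(OC)c1C(=O)c1cc(OCOC)cc2OC(C)(C)C=Cc12
F6 | step 6 | methyl 3,5-bis(methoxymethoxy)benzoate | COCOc1cc(OCOC)cc(C(=O)OC)c1
F7 | step 6 | methyl 2-bromo-3,5-bis(methoxymethoxy)benzoate | COCOc1cc(OCOC)c(Br)c(C(=O)OC)c1
F8 | step 6 | methyl 3,5-bis(methoxymethoxy)-2-(3-methylbut-2-en-1-yl)benzoate | COCOc1cc(OCOC)c(CC=C(C)C)c(C(=O)OC)c1
F9 | step 6 | methyl 3,5-dihydroxy-2-(3-methylbut-2-en-1-yl)benzoate | COC(=O)c1cc(O)cc(O)c1CC=C(C)C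
F10 | step 6 | methyl 3-hydroxy-6-(3-methylbut-2-en-1-ylidene)-5-oxocyclohexa-1,3-diene-1-carboxylate | COC(=O)C1=CC(O)=CC(=O)C1=CC=C(C)C
F11 | step 6 | methyl 7-hydroxy-2,2-dimethyl-2H-chromene-5-carboxylate | COC(=O)c1cc(O)cc2OC(C)(C)C=Cc12
F12 | step 2 | 2-bromo-3,5-dimethoxyphenol | COc1cc(O)c(Br)c(OC)c1
F13 | step 2 | (2-bromo-3,5-dimethoxyphenoxy)trimethylsilane | COc1cc(O[Si](C)(C)C)c(Br)c(OC)c1
F14 | step 2 | [2,4-dimethoxy-6-(trimethylsilyloxy)phenyl]lithium | [Li]c1c(OC)cc(OC)cc1O[Si](C)(C)C
F15 | step 2 | lithium 3,5-dimethoxy-2-(trimethylsilyl)phenoxide | COc1cc([O-])c([Si](C)(C)C)c(OC)c1.[Li+]
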